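## Retrosynthetic overview

1. The target consists of ring A (a γ-butyrolactone whose C5 is S and bears 2-methylprop-1-enyl, and whose C3 bears an exocyclic alkylidene), an (E,E)-dimethyl chain, an E-diene and ring B (a butenolide joined through C4). The last bond made is the CH=CH next to ring B, by vinylogous Horner–Wadsworth–Emmons olefination of enal 25 with phosphonate 27; ring B is bought in as 26.
2. Ring A is the only ring closed in the route (step 14). It is opened at O1–C5: enantioselective allylic lactonisation of acid 22 onto its own tertiary allylic carbonate under zerovalent palladium catalysis.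
3. The route rests on the exocyclic C3=CH double bond of ring A, in which the chain CH2 is cis to ring carbon C4 and trans to the C2 carbonyl. This is the imprint of a syn addition of two carbon groups across a propiolate, so the chain CH2–CH= bond and the C3–C4 bond are made together in one three-component carbocupration/allylation (9 + 16 + 15 → 19).
4. Grignard reagent 9 comes from geraniol (terminal allylic oxidation, methylenation, hydroboration, bromide, Mg). Allylic bromide 15 comes from the trimethylsilyl ether of 2-methylbut-3-yn-2-ol (hydroxymethylation, trans-reduction, bromide).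

Key step: step 11

Assumption: 3-methyl-3-(trimethylsilyloxy)but-1-yne (10) is taken as a catalogue compound, and the (R,R) antipode of the ligand in step 14 is assumed to lead to the 5S lactone; since the sense of induction of this new cyclisation cannot be read from precedent, the (S,S) antipode is used instead if the first experiment shows the opposite sense.

## Route

Step 1
Reactants: 1 geraniol
Product: 2 geranyl tert-butyldimethylsilyl ether
Conditions: TBSCl, imidazole, DMF, 0 °C → rt
Reagents that add atoms: tert-butyldimethylsilyl chloride, CC(C)(C)[Si](C)(C)Cl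
Why: Imidazole-promoted silylation of a primary allylic alcohol is routine, and the silyl ether masks the hydroxyl through the organometallic steps.

Step 2
Reactants: 2 geranyl tert-butyldimethylsilyl ether
Product: 3 (2E,6E)-8-[(tert-butyldimethylsilyl)oxy]-2,6-dimethylocta-2,6-dien-1-ol
Conditions: SeO2 (cat.), salicylic acid (cat.), t-BuOOH, CH2Cl2, rt
Reagents that add atoms: tert-butyl hydroperoxide, CC(C)(C)OO
Why: The SeO2-catalysed allylic oxidation (ene reaction, then [2,3]-sigmatropic shift) should select the E-methyl group of the electron-rich terminal trisubstituted alkene, the 2,3-alkene being deactivated by its allylic oxygen; any aldehyde 4 formed by over-oxidation is pooled into step 3.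

Step 3
Reactants: 3 (2E,6E)-8-[(tert-butyldimethylsilyl)oxy]-2,6-dimethylocta-2,6-dien-1-ol
Product: 4 (2E,6E)-8-[(tert-butyldimethylsilyl)oxy]-2,6-dimethylocta-2,6-dienal
Conditions: MnO2, CH2Cl2, rt
Reagents that add atoms: none
Why: MnO2 oxidation of a primary allylic alcohol should give the enal without touching the silyl ether or the E-alkene.

Step 4
Reactants: 4 (2E,6E)-8-[(tert-butyldimethylsilyl)oxy]-2,6-dimethylocta-2,6-dienal
Product: 5 tert-butyl{[(2E,6E)-3,7-dimethylnona-2,6,8-trien-1-yl]oxy}dimethylsilane
Conditions: Ph3PCH3Br, KOtBu, THF, 0 °C → rt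
Reagents that add atoms: methyltriphenylphosphonium bromide, C[P+](c1ccccc1)(c1ccccc1)c1ccccc1.[Br-]
Why: Wittig methylenation of the enal should give the terminal 1,3-diene with the E-trisubstituted alkene unchanged.

Step 5
Reactants: 5 tert-butyl{[(2E,6E)-3,7-dimethylnona-2,6,8-trien-1-yl]oxy}dimethylsilane
Product: 7 (3E,7E)-9-[(tert-butyldimethylsilyl)oxy]-3,7-dimethylnona-3,7-dien-1-ol, via B-alkyl-9-BBN adduct 6 (not isolated)
Conditions: 9-BBN, THF, 0 °C → rt; then aq. NaOH, H2O2, 0 °C
Reagents that add atoms: 9-borabicyclo[3.3.1]nonane, B1C2CCCC1CCC2 (boron of 6 only); hydrogen peroxide, OO (hydroxyl oxygen of 7)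
Why: In this hydroboration–oxidation the bulky dialkylborane should add only to the monosubstituted terminal alkene of the diene, boron going to the terminal carbon, so that oxidation gives the homoallylic primary alcohol (net one-carbon homologation of the enal).

Step 6
Reactants: 7 (3E,7E)-9-[(tert-butyldimethylsilyl)oxy]-3,7-dimethylnona-3,7-dien-1-ol
Product: 8 {[(2E,6E)-9-bromo-3,7-dimethylnona-2,6-dien-1-yl]oxy}(tert-butyl)dimethylsilane
Conditions: CBr4, PPh3, CH2Cl2, 0 °C
Reagents that add atoms: carbon tetrabromide, BrC(Br)(Br)Br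
Why: Appel bromination of an unhindered primary alcohol runs under neutral conditions that the allylic silyl ether tolerates.

Step 7
Reactants: 8 {[(2E,6E)-9-bromo-3,7-dimethylnona-2,6-dien-1-yl]oxy}(tert-butyl)dimethylsilane
Product: 9 {(3E,7E)-9-[(tert-butyldimethylsilyl)oxy]-3,7-dimethylnona-3,7-dien-1-yl}magnesium bromide (titrated THF solution, used directly)
Conditions: Mg turnings (I2-activated), THF, 40 °C
Reagents that add atoms: magnesium, [Mg]
Why: Direct magnesium insertion into a primary alkyl bromide (Grignard formation) is compatible with the silyl ether and the trisubstituted alkenes, and the homoallyl/cyclopropylcarbinyl equilibrium is degenerate for this skeleton.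

Step 8
Reactants: 10 3-methyl-3-(trimethylsilyloxy)but-1-yne
Product: 12 4-methyl-4-(trimethylsilyloxy)pent-2-yn-1-ol, via lithium acetylide 11 (not isolated)
Conditions: n-BuLi, THF, −78 °C; (CH2O)n, −78 °C → rt; aq. NH4Cl
Reagents that add atoms: n-butyllithium, CCCC[Li] (lithium of 11 only); formaldehyde (from paraformaldehyde), C=O
Why: Deprotonation of the terminal alkyne and hydroxymethylation of the lithium acetylide with formaldehyde is a standard alkynylation that leaves the tertiary silyl ether in place.

Step 9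
Reactants: 12 4-methyl-4-(trimethylsilyloxy)pent-2-yn-1-ol
Product: 13 (2E)-4-methyl-4-(trimethylsilyloxy)pent-2-en-1-ol
Conditions: NaAlH2(OCH2CH2OMe)2, THF, 0 °C; aq. potassium sodium tartrate
Reagents that add atoms: none
Why: Hydroxyl-directed trans-hydroalumination of the propargylic alcohol followed by protonolysis should give the E-allylic alcohol only, the silyloxy group being too poor a leaving group to eliminate to the allene at 0 °C.

Step 10
Reactants: 13 (2E)-4-methyl-4-(trimethylsilyloxy)pent-2-en-1-ol
Product: 15 {[(3E)-5-bromo-2-methylpent-3-en-2-yl]oxy}trimethylsilane, via allylic mesylate 14 (not isolated)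
Conditions: MsCl, Et3N, CH2Cl2, −40 °C; then LiBr, THF, −40 → 0 °C
Reagents that add atoms: methanesulfonyl chloride, CS(=O)(=O)Cl (mesyl group of 14 only); lithium bromide, [Li+].[Br-]
Why: Mesylation and SN2 displacement by bromide at the primary allylic carbon under non-acidic conditions should preserve the E-alkene and the tertiary trimethylsilyl ether.

Step 11
Reactants: 9 {(3E,7E)-9-[(tert-butyldimethylsilyl)oxy]-3,7-dimethylnona-3,7-dien-1-yl}magnesium bromide; 16 ethyl propiolate; 15 {[(3E)-5-bromo-2-methylpent-3-en-2-yl]oxy}trimethylsilane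
Product: 19 ethyl (2E,6E,10E)-12-[(tert-butyldimethylsilyl)oxy]-6,10-dimethyl-2-[(2E)-4-methyl-4-(trimethylsilyloxy)pent-2-en-1-yl]dodeca-2,6,10-trienoate, via alkylcopper 17 (not isolated), via α-cuprio acrylate 18 (not isolated)
Conditions: CuBr·SMe2 (1.05 equiv), THF, −78 → −45 °C; 16, −78 °C; then 15, HMPA, −78 → −30 °C; aq. NH4Cl/NH3
Reagents that add atoms: CuBr·SMe2, Br[Cu].CSC (copper of 17 and 18 only)
Why: Transmetalation of 9 with CuBr·SMe2 gives the alkylcopper 17, which adds syn across the triple bond of 16 (carbocupration), the alkyl group going to the β-carbon and copper to the α-carbon, so that the α-cuprio acrylate 18 has copper cis to the new chain CH2. Allylation of the C–Cu bond by 15 then proceeds with retention (oxidative addition to a trivalent allylcopper and reductive elimination), placing the future ring A C4H2 cis to the chain and the ester trans to it, which is the geometry of the ring A alkylidene. The closest known reaction type is the low-temperature carbocupration of propiolate esters with magnesium-derived alkylcoppers and trapping of the vinylcopper by allylic halides, applied here to a functionalised homoallyl group and a substituted allylic bromide. No ring is closed and no stereocentre is formed; the step makes the chain CH2–CH= bond and the C3–C4 bond of the future ring A. Two selectivities are needed: the alkene geometry, secured by holding 18 at or below −30 °C so that it cannot equilibrate through the copper allenoate, and SN2 over SN2' allylation, secured by the fully substituted silyloxy-bearing carbon next to the γ-carbon of 15, which leaves the primary carbon as the only accessible terminus. One equivalent of copper salt per Grignard reagent leaves no free organomagnesium to attack the ester, and the silyl ethers and trisubstituted alkenes are inert.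

Step 12
Reactants: 19 ethyl (2E,6E,10E)-12-[(tert-butyldimethylsilyl)oxy]-6,10-dimethyl-2-[(2E)-4-methyl-4-(trimethylsilyloxy)pent-2-en-1-yl]dodeca-2,6,10-trienoate
Product: 20 (2E,6E,10E)-12-[(tert-butyldimethylsilyl)oxy]-2-[(2E)-4-hydroxy-4-methylpent-2-en-1-yl]-6,10-dimethyldodeca-2,6,10-trienoic acid
Conditions: LiOH·H2O, THF/MeOH/H2O, 40 °C; then 1 M HCl to pH 3–4, 0 °C, 20 min
Reagents that add atoms: lithium hydroxide, [Li+].[OH-] (carboxyl oxygen)
Why: Saponification of the hindered conjugated ester should also remove the labile tertiary trimethylsilyl ether (in the alkaline methanolic medium or at the latest on acidification) while the primary TBS ether survives.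

Step 13
Reactants: 20 (2E,6E,10E)-12-[(tert-butyldimethylsilyl)oxy]-2-[(2E)-4-hydroxy-4-methylpent-2-en-1-yl]-6,10-dimethyldodeca-2,6,10-trienoic acid
Product: 22 (2E,6E,10E)-2-{(2E)-4-[(tert-butoxycarbonyl)oxy]-4-methylpent-2-en-1-yl}-12-[(tert-butyldimethylsilyl)oxy]-6,10-dimethyldodeca-2,6,10-trienoic acid, via dilithium alkoxide carboxylate 21 (not isolated)
Conditions: LiN(SiMe3)2 (2.2 equiv), THF, −78 °C; Boc2O (1.1 equiv), −78 → 0 °C; AcOH quench; used without chromatography
Reagents that add atoms: LiN(SiMe3)2, [Li]N([Si](C)(C)C)[Si](C)(C)C (lithium of 21 only); di-tert-butyl dicarbonate, CC(C)(C)OC(=O)OC(=O)OC(C)(C)C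
Why: In this O-acylation of a lithium alkoxide the tertiary alkoxide of the dianion is by far the stronger nucleophile towards Boc2O, and any mixed anhydride formed at the carboxylate should revert to the acid on work-up.

Step 14
Reactants: 22 (2E,6E,10E)-2-{(2E)-4-[(tert-butoxycarbonyl)oxy]-4-methylpent-2-en-1-yl}-12-[(tert-butyldimethylsilyl)oxy]-6,10-dimethyldodeca-2,6,10-trienoic acid
Product: 23 (3E,5S)-3-{(4E,8E)-10-[(tert-butyldimethylsilyl)oxy]-4,8-dimethyldeca-4,8-dien-1-ylidene}-5-(2-methylprop-1-en-1-yl)dihydrofuran-2(3H)-one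
Conditions: Pd2(dba)3·CHCl3 (2.5 mol %), (1R,2R)-N,N'-bis[2-(diphenylphosphanyl)benzoyl]cyclohexane-1,2-diamine (7.5 mol %), Et3N (1 equiv), CH2Cl2, 0 °C → rt; stopped at full conversion
Reagents that add atoms: none
Why: Proposed new method: zerovalent palladium bound to the C2-symmetric bisphosphine should ionise the tertiary Boc carbonate (losing CO2 and tert-butoxide) to a 1-alkyl-3,3-dimethyl-π-allyl complex, and the carboxylate then attacks the secondary allyl terminus on the face opposite the metal in a 5-exo closure of ring A, attack at the CMe2 terminus being hindered and leading to a strained seven-membered ring; the two diastereomeric π-allyl complexes can interconvert by η3–η1–η3 slippage through the CMe2 terminus, so the C5 configuration is set under catalyst (ligand) control in the C–O bond-forming event; the closest known reaction types are asymmetric palladium-catalysed allylic substitutions with oxygen nucleophiles (intramolecular phenol and alcohol cyclisations onto trisubstituted allyl carbonates, intermolecular carboxylate alkylations), whereas an enantioselective intramolecular carboxylate capture to a γ-lactone is not established; Et3N keeps the acid as its carboxylate to suppress acid-promoted background ionisation.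

Step 15
Reactants: 23 (3E,5S)-3-{(4E,8E)-10-[(tert-butyldimethylsilyl)oxy]-4,8-dimethyldeca-4,8-dien-1-ylidene}-5-(2-methylprop-1-en-1-yl)dihydrofuran-2(3H)-one
Product: 24 (3E,5S)-3-[(4E,8E)-10-hydroxy-4,8-dimethyldeca-4,8-dien-1-ylidene]-5-(2-methylprop-1-en-1-yl)dihydrofuran-2(3H)-one
Conditions: HF·pyridine, pyridine, THF, 0 °C → rt
Reagents that add atoms: none
Why: Fluoride-mediated cleavage of the primary TBS ether under pyridine-buffered conditions should spare the allylic lactone, its C5 stereocentre and the alkylidene.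

Step 16
Reactants: 24 (3E,5S)-3-[(4E,8E)-10-hydroxy-4,8-dimethyldeca-4,8-dien-1-ylidene]-5-(2-methylprop-1-en-1-yl)dihydrofuran-2(3H)-one
Product: 25 (2E,6E,10E)-3,7-dimethyl-10-[(5S)-5-(2-methylprop-1-en-1-yl)-2-oxodihydrofuran-3(2H)-ylidene]deca-2,6-dienal
Conditions: MnO2, CH2Cl2, rt
Reagents that add atoms: none
Why: MnO2 oxidation of the primary allylic alcohol under neutral conditions should give the E-enal without disturbing ring A.

Step 17
Reactants: 26 4-(bromomethyl)furan-2(5H)-one
Product: 27 diethyl [(5-oxo-2,5-dihydrofuran-3-yl)methyl]phosphonate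
Conditions: P(OEt)3, toluene, 110 °C
Reagents that add atoms: triethyl phosphite, CCOP(OCC)OCC
Why: Michaelis–Arbuzov reaction of a reactive allylic bromide with triethyl phosphite should give the phosphonate directly.

Step 18
Reactants: 27 diethyl [(5-oxo-2,5-dihydrofuran-3-yl)methyl]phosphonate; 25 (2E,6E,10E)-3,7-dimethyl-10-[(5S)-5-(2-methylprop-1-en-1-yl)-2-oxodihydrofuran-3(2H)-ylidene]deca-2,6-dienal
Product: 29 (3E,5S)-3-[(4E,8E,10E)-4,8-dimethyl-11-(5-oxo-2,5-dihydrofuran-3-yl)undeca-4,8,10-trien-1-ylidene]-5-(2-methylprop-1-en-1-yl)dihydrofuran-2(3H)-one (CNP0187251.1), via lithiated phosphonate 28 (not isolated)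
Conditions: 27 (1.3 equiv), LiN(SiMe3)2 (1.2 equiv), THF, −78 °C; then 25, −78 → 0 °C; aq. NH4Cl
Reagents that add atoms: LiN(SiMe3)2, [Li]N([Si](C)(C)C)[Si](C)(C)C (lithium of 28 only)
Why: In this vinylogous Horner–Wadsworth–Emmons olefination the delocalised phosphonate anion should add to the enal through its phosphorus-bearing carbon and eliminate phosphate to give the E-disubstituted alkene, while the preformed, weakly basic anion leaves ring A and its C5 stereocentre untouched.

## Compound list

1 | geraniol, (2E)-3,7-dimethylocta-2,6-dien-1-ol | CC(C)=CCC/C(C)=C/CO | starting material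
2 | geranyl tert-butyldimethylsilyl ether | CC(C)=CCC/C(C)=C/CO[Si](C)(C)C(C)(C)C | intermediate
3 | (2E,6E)-8-[(tert-butyldimethylsilyl)oxy]-2,6-dimethylocta-2,6-dien-1-ol | OC/C(C)=C/CC/C(C)=C/CO[Si](C)(C)C(C)(C)C | intermediate
4 | (2E,6E)-8-[(tert-butyldimethylsilyl)oxy]-2,6-dimethylocta-2,6-dienal | O=C/C(C)=C/CC/C(C)=C/CO[Si](C)(C)C(C)(C)C | intermediate
5 | tert-butyl{[(2E,6E)-3,7-dimethylnona-2,6,8-trien-1-yl]oxy}dimethylsilane | C=C/C(C)=C/CC/C(C)=C/CO[Si](C)(C)C(C)(C)C | intermediate
6 | 9-{(3E,7E)-9-[(tert-butyldimethylsilyl)oxy]-3,7-dimethylnona-3,7-dien-1-yl}-9-borabicyclo[3.3.1]nonane (not isolated) | C1CC2CCCC(C1)B2CC/C(C)=C/CC/C(C)=C/CO[Si](C)(C)C(C)(C)C | intermediate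
7 | (3E,7E)-9-[(tert-butyldimethylsilyl)oxy]-3,7-dimethylnona-3,7-dien-1-ol | OCC/C(C)=C/CC/C(C)=C/CO[Si](C)(C)C(C)(C)C | intermediate
8 | {[(2E,6E)-9-bromo-3,7-dimethylnona-2,6-dien-1-yl]oxy}(tert-butyl)dimethylsilane | BrCC/C(C)=C/CC/C(C)=C/CO[Si](C)(C)C(C)(C)C | intermediate
9 | {(3E,7E)-9-[(tert-butyldimethylsilyl)oxy]-3,7-dimethylnona-3,7-dien-1-yl}magnesium bromide | Br[Mg]CC/C(C)=C/CC/C(C)=C/CO[Si](C)(C)C(C)(C)C | intermediate
10 | 3-methyl-3-(trimethylsilyloxy)but-1-yne | C#CC(C)(C)O[Si](C)(C)C | starting material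
11 | lithium acetylide of 10 (not isolated) | [Li]C#CC(C)(C)O[Si](C)(C)C | intermediate
12 | 4-methyl-4-(trimethylsilyloxy)pent-2-yn-1-ol | OCC#CC(C)(C)O[Si](C)(C)C | intermediate
13 | (2E)-4-methyl-4-(trimethylsilyloxy)pent-2-en-1-ol | OC/C=C/C(C)(C)O[Si](C)(C)C | intermediate
14 | (2E)-4-methyl-4-(trimethylsilyloxy)pent-2-en-1-yl methanesulfonate (not isolated) | CS(=O)(=O)OC/C=C/C(C)(C)O[Si](C)(C)C | intermediate
15 | {[(3E)-5-bromo-2-methylpent-3-en-2-yl]oxy}trimethylsilane | BrC/C=C/C(C)(C)O[Si](C)(C)C | intermediate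
16 | ethyl propiolate | C#CC(=O)OCC | starting material
17 | {(3E,7E)-9-[(tert-butyldimethylsilyl)oxy]-3,7-dimethylnona-3,7-dien-1-yl}copper, as its MgBr2/SMe2 complex (not isolated) | [Cu]CC/C(C)=C/CC/C(C)=C/CO[Si](C)(C)C(C)(C)C | intermediate
18 | ethyl (2Z,6E,10E)-12-[(tert-butyldimethylsilyl)oxy]-2-cuprio-6,10-dimethyldodeca-2,6,10-trienoate (not isolated) | CCOC(=O)/C([Cu])=C/CC/C(C)=C/CC/C(C)=C/CO[Si](C)(C)C(C)(C)C | intermediate
19 | ethyl (2E,6E,10E)-12-[(tert-butyldimethylsilyl)oxy]-6,10-dimethyl-2-[(2E)-4-methyl-4-(trimethylsilyloxy)pent-2-en-1-yl]dodeca-2,6,10-trienoate | C[Si](C)(C)OC(C)(C)/C=C/C/C(=C\CC/C(C)=C/CC/C(C)=C/CO[Si](C)(C)C(C)(C)C)C(=O)OCC | intermediate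
20 | (2E,6E,10E)-12-[(tert-butyldimethylsilyl)oxy]-2-[(2E)-4-hydroxy-4-methylpent-2-en-1-yl]-6,10-dimethyldodeca-2,6,10-trienoic acid | CC(C)(O)/C=C/C/C(=C\CC/C(C)=C/CC/C(C)=C/CO[Si](C)(C)C(C)(C)C)C(=O)O | intermediate
21 | dilithium alkoxide carboxylate of 20 (not isolated) | [Li]OC(C)(C)/C=C/C/C(=C\CC/C(C)=C/CC/C(C)=C/CO[Si](C)(C)C(C)(C)C)C(=O)O[Li] | intermediate
22 | (2E,6E,10E)-2-{(2E)-4-[(tert-butoxycarbonyl)oxy]-4-methylpent-2-en-1-yl}-12-[(tert-butyldimethylsilyl)oxy]-6,10-dimethyldodeca-2,6,10-trienoic acid | CC(C)(C)OC(=O)OC(C)(C)/C=C/C/C(=C\CC/C(C)=C/CC/C(C)=C/CO[Si](C)(C)C(C)(C)C)C(=O)O | intermediate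
23 | (3E,5S)-3-{(4E,8E)-10-[(tert-butyldimethylsilyl)oxy]-4,8-dimethyldeca-4,8-dien-1-ylidene}-5-(2-methylprop-1-en-1-yl)dihydrofuran-2(3H)-one | CC(C)=C[C@@H]1C/C(=C\CC/C(C)=C/CC/C(C)=C/CO[Si](C)(C)C(C)(C)C)C(=O)O1 | intermediate
24 | (3E,5S)-3-[(4E,8E)-10-hydroxy-4,8-dimethyldeca-4,8-dien-1-ylidene]-5-(2-methylprop-1-en-1-yl)dihydrofuran-2(3H)-one | CC(C)=C[C@@H]1C/C(=C\CC/C(C)=C/CC/C(C)=C/CO)C(=O)O1 | intermediate
25 | (2E,6E,10E)-3,7-dimethyl-10-[(5S)-5-(2-methylprop-1-en-1-yl)-2-oxodihydrofuran-3(2H)-ylidene]deca-2,6-dienal | CC(C)=C[C@@H]1C/C(=C\CC/C(C)=C/CC/C(C)=C/C=O)C(=O)O1 | intermediate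
26 | 4-(bromomethyl)furan-2(5H)-one | BrCC1=CC(=O)OC1 | starting material
27 | diethyl [(5-oxo-2,5-dihydrofuran-3-yl)methyl]phosphonate | CCOP(=O)(CC1=CC(=O)OC1)OCC | intermediate
28 | lithiated phosphonate from 27, drawn C-lithiated, a delocalised dienolate (not isolated) | CCOP(=O)(C([Li])C1=CC(=O)OC1)OCC | intermediate
29 | (3E,5S)-3-[(4E,8E,10E)-4,8-dimethyl-11-(5-oxo-2,5-dihydrofuran-3-yl)undeca-4,8,10-trien-1-ylidene]-5-(2-methylprop-1-en-1-yl)dihydrofuran-2(3H)-one | CC(C)=C[C@@H]1C/C(=C\CC/C(C)=C/CC/C(C)=C/C=C/C2=CC(=O)OC2)C(=O)O1 | target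

## Step count and risks

Total step count: 18. Longest linear sequence: 14 steps (steps 1–7, 11–16 and 18).

Steps most likely to fail:

1. Step 14 (proposed new method). The risk is poor facial discrimination in the C–O bond-forming event, or erosion of enantiomeric purity when the allylic C5–O bond of the product re-ionises on palladium, together with competing β-hydride elimination of the π-allyl intermediate to a diene. The fallback uses known chemistry, sets out from 19 and returns at 23. The tertiary trimethylsilyl ether of 19 is cleaved selectively (AcOH/THF/H2O, rt) to the ethyl hydroxy ester F1. Babler–Dauben oxidative transposition with pyridinium chlorochromate, [C5H5NH][CrO3Cl], in CH2Cl2 gives the β,β-dimethyl enone F2. Corey–Bakshi–Shibata reduction with the (R)-methyl oxazaborolidine and catecholborane at −78 °C, the alkenyl group acting as the larger substituent, should give the (S)-allylic alcohol F3. Catalytic NaH in THF at 0 °C closes the lactone to 23.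

2. Step 11. The risk is loss of alkene geometry by equilibration of the vinylcopper through the copper allenoate before it is allylated, sluggish allylation of the vinylcopper, or partial SN2' capture. The fallback sets out from 9 and 15 and returns at 19. Grignard reagent 9 is formylated with DMF (Bouveault aldehyde synthesis) to the aldehyde F4. Triethyl phosphonoacetate is alkylated with 15 (NaH, THF) to the α-allylated phosphonoacetate F5. Horner–Wadsworth–Emmons olefination of F4 with F5 (NaH, THF, 0 °C) should give 19 as the major E isomer, to be separated from the Z isomer by chromatography; this trades the stereospecific cupration for a thermodynamically biased olefination.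

3. Step 18. The risk is reaction of the ambident butenolide anion through ring carbons C5 or C3 (aldol pathways), proton transfer to the anion, and base-induced degradation of the polyene product. The fallback sets out from 25 and returns at 29. Takai–Utimoto borylolefination of 25 (Cl2CHBpin, CrCl2, LiI, THF, rt) gives the (E,E)-dienyl pinacol boronate F6. Suzuki–Miyaura coupling of F6 with commercial 4-bromofuran-2(5H)-one (PdCl2(dppf), aq. K3PO4, THF, rt) then forms the diene–ring B C–C bond and gives 29 without strong base.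

## Further compounds

F1 | step 14 | ethyl (2E,6E,10E)-12-[(tert-butyldimethylsilyl)oxy]-2-[(2E)-4-hydroxy-4-methylpent-2-en-1-yl]-6,10-dimethyldodeca-2,6,10-trienoate | CC(C)(O)/C=C/C/C(=C\CC/C(C)=C/CC/C(C)=C/CO[Si](C)(C)C(C)(C)C)C(=O)OCC
F2 | step 14 | ethyl (2E,6E,10E)-12-[(tert-butyldimethylsilyl)oxy]-6,10-dimethyl-2-(4-methyl-2-oxopent-3-en-1-yl)dodeca-2,6,10-trienoate | CC(C)=CC(=O)C/C(=C\CC/C(C)=C/CC/C(C)=C/CO[Si](C)(C)C(C)(C)C)C(=O)OCC
F3 | step 14 | ethyl (2E,6E,10E)-12-[(tert-butyldimethylsilyl)oxy]-2-[(2S)-2-hydroxy-4-methylpent-3-en-1-yl]-6,10-dimethyldodeca-2,6,10-trienoate | CC(C)=C[C@@H](O)C/C(=C\CC/C(C)=C/CC/C(C)=C/CO[Si](C)(C)C(C)(C)C)C(=O)OCC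
F4 | step 11 | (4E,8E)-10-[(tert-butyldimethylsilyl)oxy]-4,8-dimethyldeca-4,8-dienal | O=CCC/C(C)=C/CC/C(C)=C/CO[Si](C)(C)C(C)(C)C
F5 | step 11 | ethyl (4E)-2-(diethoxyphosphoryl)-6-methyl-6-(trimethylsilyloxy)hept-4-enoate | CCOC(=O)C(C/C=C/C(C)(C)O[Si](C)(C)C)P(=O)(OCC)OCC
F6 | step 18 | (3E,5S)-3-[(4E,8E,10E)-4,8-dimethyl-11-(4,4,5,5-tetramethyl-1,3,2-dioxaborolan-2-yl)undeca-4,8,10-trien-1-ylidene]-5-(2-methylprop-1-en-1-yl)dihydrofuran-2(3H)-one | CC(C)=C[C@@H]1C/C(=C\CC/C(C)=C/CC/C(C)=C/C=C/B2OC(C)(C)C(C)(C)O2)C(=O)O1
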